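Readings and results stem from a simulated flask with constants of no real substance.

At 12 min the flask stands past the last readings, which end at 10.0 min.

in all of them: J 0.050 M
- south: E 0.060 M; G 1.2 mM; run made earlier
- south-east: E 0.060 M; G 2.7 mM; run made earlier
- east: E 0.12 M; G 1.8 mM; run made earlier
- flask: E 0.0600 M; G 1.8 mM; time 12 min
- south (time / min: Z / %, J / %): 2.00: 1.4, 98.6; 4.00: 2.9, 97.0; 6.00: 6.3, 93.2; 8.00: 10.1, 89.0; 10.0: 12.9, 86.1
- south-east (time / min: Z / %, J / %): 2.00: 2.0, 97.1; 4.00: 6.6, 92.1; 6.00: 13.2, 86.4; 8.00: 18.9, 80.6; 10.0: 24.7, 74.0
- east (time / min: Z / %, J / %): 0.833: 0.4, 99.4; 2.50: 2.0, 96.6; 4.00: 5.0, 94.8; 6.00: 7.9, 89.7; 10.0: 18.1, 81.4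

(standard deviation of a reading: 0.5 percentage points)
- solid, in amounts per volume of the solution: E
- the numbers in the tables scatter with a standard deviation of 0.5 percentage points
- at the start none of E is in solution
- Thursday's: doubling the dissolution coefficient of E, all else as stated
- Tuesday's: doubling the amount of G, all else as stated
- Saturday's: doubling the solubility of E, all else as stated
- amount of Z at 12 min, in percent of the J charged
- the change that raises the amount of Z at 12 min, in percent of the J charged most ("none" if none brings more than 2 percentage points) (Thursday's / Tuesday's / Saturday's / none)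
- amount of Z at 12 min, in percent of the J charged, after Tuesday's

J is the limiting reagent, 0.050 M against 0.0600 M of E, so the end state has the J charged as its ceiling for Z. The approach is read from the east run, which has the flask's [G]: it climbs 0.0255 min⁻¹ between 6.00 min and 10.0 min. This is its late slope, the fraction of the J charged turned into Z per minute.

South has less G than the flask and south-east more, so each last reading, extended at that run's own late slope, gives one side of a bracket, an estimate that carries the scatter of the readings:

low side, south: 16.2%

high side, south-east: 30.4%

Interpolating those two runs to 1.8 mM of G gives 17.6% at 10.0 min. East read 18.1% there with twice the E, a gap about equal to the scatter. East can therefore stand in for the flask, which tightens the reckoning here to: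

east: 23.2%

The forecast gives 22.5% (20.5% to 24.5%), 34% after Tuesday's and Saturday's as best, holding “so the solid charge hardly matters”.

The flask gives 22.8%, inside the bracket. Tuesday's is best, gaining 15 percentage points against 12 points for Saturday's and 5.3 points for Thursday's, and reaches 38.1%.

    Q + G ⇌ X (K = 7.80 M⁻¹, k = 6.70 M⁻¹ s⁻¹)
    J + X ⇌ L (K = 48.0 M⁻¹, k = 9.20 M⁻¹ s⁻¹)
    L → G + Z (k = 0.0640 s⁻¹)
    E ⇌ Q, rate k4*(cs4 - [Q]) while solid is left; crystals form when [Q] > cs4 (solubility = 32.0 mM, k = 0.00330 s⁻¹)

For the same flask read at 30 min, the east run's late slope carried on from the reckoning gives a line at: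

69.1%

It reads 57.9%, lower than the line by 11 points. Between the two times Z in the flask climbs 0.0195 min⁻¹ on average, less than the late slope read in the east run, while J falls from 76.6% to 41.7%.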